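(Readings and results are calculated for an exercise.)

Run colder, at 10 °C, the target still stood at 15.9% after 30.0 h, above the 8.95% at which the last two readings of the dusk run at 25 °C stood level from 12.0 h on. The dusk run is the flask asked about, followed so far, and I wanted from it one quantity: the equilibrium share, the plateau target over the pool of target plus whatever it relaxes into.

the same everywhere: starting material 19 mM; coupling partner 1.05 equiv
- dusk: protic impurity 5.7 mM; temperature 25 °C; the very flask that is asked about, followed so far
- autumn: protic impurity 5.7 mM; temperature 10 °C; run made earlier
- flask: protic impurity 5.70 mM; temperature 25 °C; time 20 h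

| run | time / h | target / % |
|---|---|---|
| dusk | 2.50 | 31.0 |
| dusk | 5.00 | 19.2 |
| dusk | 6.00 | 13.8 |
| dusk | 10.0 | 10.8 |
| dusk | 12.0 | 9.0 |
| dusk | 15.0 | 8.9 |
| autumn | 5.00 | 26.2 |
| autumn | 10.0 | 32.1 |
| autumn | 12.0 | 32.3 |
| autumn | 20.0 | 25.6 |
| autumn | 25.0 | 20.3 |
| autumn | 30.0 | 15.9 |

(scatter of a reading: 1 percentage point)

- Friday's: at 20 h take out 90% of the target then present, then wait 20 h
- Sunday's: at 20 h raise the temperature by 25 K, then wait 20 h
- Thursday's: at 20 h add coupling partner, 100% of the amount charged, then wait 20 h
- Wednesday's: change nothing and wait 20 h more

* target, in percent of the starting material first charged, at 20 h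
* the option that brings most further target ("none" if no option brings more than 2 percentage points) (Friday's / Sunday's / Thursday's / Wednesday's / none)
* target present, with what was taken out counted in, in percent of the starting material first charged, after Friday's
* target present, with what was taken out counted in, in percent of the starting material first charged, after Wednesday's

- target taken out counts as made
- additions bring no volume worth counting

I ordered the flask by time scales. First came the making of target, already past its peak by my reading: the dusk run was falling from 2.50 h on. Next came relaxation. Between the first and third readings I read the excess over the plateau falling at 0.433 h⁻¹, a half-life of 1.60 h. Carried back to the start, that excess is 65.0%, so I read a pool of 74.0% and an equilibrium share of 0.121.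

The asked time stood far beyond that half-life: by 20 h I reckoned the excess at 0.0113%, hardly any of the plateau, so I expected the plateau at 20 h and no gain from Wednesday's. Friday's removes 90% of the plateau, and the share of the remaining pool comes back, for 16.0% in total.

Sunday's overtakes that once the share reaches 0.217. The autumn slope held at 0.0464 h⁻¹, then 0.0489 h⁻¹, without levelling, which I read as a low plateau there. I therefore took the share to rise with temperature and chose Sunday's, without a size for it.

The forecast gave 8.8% now, 16% after Friday's and 8.8% after Wednesday's, and named Friday's best, saying “The effect of heating is unknown”. It read the decay at roughly 0.33 per hour, where I read 0.433 h⁻¹.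

The flask gives 9.46%, then 16.9% after Friday's and 9.46% after Wednesday's; Sunday's is best, bringing 34 percentage points against 7.4 points for Friday's.

    starting material + protic impurity → quenched substrate (k = 1.40 M⁻¹ min⁻¹, Ea = 56.0 kJ mol⁻¹)
    target ⇌ isomer of the product B (K = 6.60, k = 0.00750 min⁻¹, Ea = 86.0 kJ mol⁻¹, ΔH = −74.0 kJ mol⁻¹)
    coupling partner + loose pair → isomer of the product A (k = 41000 M⁻¹ min⁻¹, Ea = 39.0 kJ mol⁻¹)
    coupling partner + tight pair → target (k = 16000 M⁻¹ min⁻¹, Ea = 46.0 kJ mol⁻¹)
    starting material ⇌ tight pair (K = 4.50 × 10⁻⁴, k = 0.0160 min⁻¹, Ea = 102 kJ mol⁻¹, ΔH = −22.0 kJ mol⁻¹)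
    tight pair ⇌ loose pair (K = 3.00, k = 12.0 min⁻¹, Ea = 67.0 kJ mol⁻¹, ΔH = −45.0 kJ mol⁻¹)
    (constants at 25 °C)

At 20 h the flask held 9.46% of target beside 62.4% of isomer of the product B, a share of 0.132 against my reading of 0.121. The neighbour flask, with 23 mM of protic impurity, ended with 61.9% of quenched substrate and 1.69% of isomer of the product A. Subtracted from the charge, these leave a pool of 36.4%, and my share of that pool is 4.40%. The neighbour flask held 4.79% of target.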